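**Plan**

1. Atoms carry the numbers of the target SMILES (C1–O34). Ring A = carbocycle C2/C3/C4/C5/C6/C12/C15, ring B = cyclopentanol C5–C9, ring C = cyclohexane C18/C19/C29/C30/C31/C32, ring D = oxepane C19/C21/C22/C23/C25/O28/C29.
2. Cuts: C15–C16 (copper-catalysed anti-SN2′ union of the two halves); C9–C5 (ring B, SmI2 ketyl–olefin closure, possible because C9 is a tertiary carbinol cis-fused to ring A with O11 anti to C4); C4=C5 (ring A, metathesis); C6–C12 (allylic alkylation); O28–C25 (ring D, epoxide opening); C18–C17 (Claisen); C32–O34 (iodolactonisation).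
3. Forward: acyclic trienone → ring A → ring B (step 10); separately 2-methylcyclohexane-1,3-dione (ring C) → ring D → C32 carbinol and C16/C17 side chain; the halves are joined at C15–C16 and desilylated.
4. Stereochemistry: C6 from iridium-catalysed allylic alkylation; C5 and C9 from the key step; the C3 carbinol (CBS) is relayed to C15 in the coupling; C19/C29 from a CBS desymmetrisation; C23 from a Shi epoxidation; the C31 carbinol (CBS) is relayed to C18 by Claisen rearrangement and on to C32 by cis-lactonisation.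

Key step: step 10

Remark: the SMILES fixes a cis ring C/D fusion (C20 methyl and H29 on the same face) with O34 syn to C17; every step is planned for exactly this stereoisomer.

**Ring A/B half**

Step 1
Reactants: 1 hex-5-en-2-one
Product: 2 2-(but-3-en-1-yl)-2-methyl-1,3-dioxolane
Conditions: HOCH2CH2OH, p-TsOH (cat.), benzene, reflux, Dean–Stark
Reagents that add atoms: ethylene glycol, OCCO
Why: Acid-catalysed ketalisation with azeotropic removal of water masks the methyl ketone (C9) against the hydride, ylide and Grignard reagents of steps 4–7.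

Step 2
Reactants: 2 2-(but-3-en-1-yl)-2-methyl-1,3-dioxolane, 3 allyl methyl carbonate
Product: 4 methyl (2E)-5-(2-methyl-1,3-dioxolan-2-yl)pent-2-en-1-yl carbonate
Conditions: second-generation Grubbs catalyst RuCl2(=CHPh)(PCy3)(H2IMes) (3 mol %), 3 (4 equiv), CH2Cl2, 40 °C
Reagents that add atoms: none
Why: Olefin cross-metathesis of a terminal alkene with an excess of an allyl carbonate should give the linear E allylic carbonate under thermodynamic control.

Step 3
Reactants: 4 methyl (2E)-5-(2-methyl-1,3-dioxolan-2-yl)pent-2-en-1-yl carbonate, 5 1-methoxy-2-methyl-1-(trimethylsilyloxy)prop-1-ene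
Product: 6 methyl (3S)-2,2-dimethyl-3-[2-(2-methyl-1,3-dioxolan-2-yl)ethyl]pent-4-enoate
Conditions: [Ir(cod)Cl]2 (2 mol %), O,O′-(1,1′-binaphthyl-2,2′-diyl)-N,N-bis(1-phenylethyl)phosphoramidite (4 mol %; the enantiomer that gives (S)-6, expected to be (Ra,R,R)), CsF (10 mol %), THF, 40 °C
Reagents that add atoms: none
Why: Iridium-catalysed branched-selective allylic alkylation with a silyl ketene acetal: the cyclometalated iridium–phosphoramidite complex directs the nucleophile to the substituted allyl terminus on one face, which forms the C6–C12 bond and sets C6 as (S) (the mirror-image ligand would give the antipode).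

Step 4
Reactants: 6 methyl (3S)-2,2-dimethyl-3-[2-(2-methyl-1,3-dioxolan-2-yl)ethyl]pent-4-enoate
Product: 7 (3S)-2,2-dimethyl-3-[2-(2-methyl-1,3-dioxolan-2-yl)ethyl]pent-4-enal
Conditions: i-Bu2AlH (1.1 equiv), CH2Cl2, −78 °C; Rochelle salt work-up
Reagents that add atoms: none
Why: Half-reduction of an ester: the aluminium hemiacetal of this neopentyl ester should persist at −78 °C and release the aldehyde (C15) only on work-up.

Step 5
Reactants: 7 (3S)-2,2-dimethyl-3-[2-(2-methyl-1,3-dioxolan-2-yl)ethyl]pent-4-enal, 8 methyl 2-[bis(2,2,2-trifluoroethoxy)phosphoryl]propanoate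
Product: 9 methyl (2Z,5S)-2,4,4-trimethyl-5-[2-(2-methyl-1,3-dioxolan-2-yl)ethyl]hepta-2,6-dienoate
Conditions: KN(SiMe3)2, 18-crown-6, THF, −78 → −40 °C
Reagents that add atoms: none
Why: Still–Gennari olefination: the trifluoroethyl phosphonate eliminates faster than its adducts equilibrate, so the Z trisubstituted enoate (C12 and C3 cis across C2=C15), as ring A needs, should form.

Step 6
Reactants: 9 methyl (2Z,5S)-2,4,4-trimethyl-5-[2-(2-methyl-1,3-dioxolan-2-yl)ethyl]hepta-2,6-dienoate
Product: 10 (2Z,5S)-N-methoxy-N,2,4,4-tetramethyl-5-[2-(2-methyl-1,3-dioxolan-2-yl)ethyl]hepta-2,6-dienamide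
Conditions: MeNH(OMe)·HCl, i-PrMgCl, THF, −20 → 0 °C
Reagents that add atoms: N,O-dimethylhydroxylamine hydrochloride, CNOC.Cl
Why: Aminolysis of the ester by the magnesium amide of N,O-dimethylhydroxylamine (Weinreb amide formation) prepares C3 for a single Grignard addition without touching the Z olefin.

Step 7
Reactants: 10 (2Z,5S)-N-methoxy-N,2,4,4-tetramethyl-5-[2-(2-methyl-1,3-dioxolan-2-yl)ethyl]hepta-2,6-dienamide, 11 vinylmagnesium bromide
Product: 12 (4Z,7S)-4,6,6-trimethyl-7-[2-(2-methyl-1,3-dioxolan-2-yl)ethyl]nona-1,4,8-trien-3-one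
Conditions: CH2=CHMgBr, THF, 0 °C; inverse quench into cold 1 M HCl
Reagents that add atoms: none
Why: Grignard addition to a Weinreb amide stops at the chelated tetrahedral intermediate, so the vinyl ketone (C3, C4) forms without over-addition; the cold acidic quench prevents conjugate addition of the liberated amine.

Step 8
Reactants: 12 (4Z,7S)-4,6,6-trimethyl-7-[2-(2-methyl-1,3-dioxolan-2-yl)ethyl]nona-1,4,8-trien-3-one
Product: 13 (5S)-2,4,4-trimethyl-5-[2-(2-methyl-1,3-dioxolan-2-yl)ethyl]cyclohepta-2,6-dien-1-one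
Conditions: second-generation Hoveyda–Grubbs catalyst RuCl2(=CH-C6H4-2-O-i-Pr)(H2IMes) (5 mol %), toluene (2 mM), 80 °C
Reagents that add atoms: none
Why: Ring-closing metathesis of the vinyl ketone with the C6 vinyl group forms C4=C5 and closes ring A; the Z C2=C15 olefin holds the two termini close and the trisubstituted olefin is not attacked.

Step 9
Reactants: 13 (5S)-2,4,4-trimethyl-5-[2-(2-methyl-1,3-dioxolan-2-yl)ethyl]cyclohepta-2,6-dien-1-one
Product: 14 (5S)-2,4,4-trimethyl-5-(3-oxobutyl)cyclohepta-2,6-dien-1-one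
Conditions: PPTS, acetone–H2O (10:1), 50 °C
Reagents that add atoms: water, O
Why: Mild acid-catalysed ketal hydrolysis frees the C9 methyl ketone under conditions too weak to ionise or isomerise the cross-conjugated dienone.

Step 10
Reactants: 14 (5S)-2,4,4-trimethyl-5-(3-oxobutyl)cyclohepta-2,6-dien-1-one
Product: 15 (1S,3aS,8aS)-1-hydroxy-1,4,4,6-tetramethyl-2,3,3a,4,8,8a-hexahydroazulen-7(1H)-one (cis-fused rings A/B)
Conditions: SmI2 (2.3 equiv, 0.1 M in THF), HMPA (8 equiv), t-BuOH (2 equiv), THF, −78 °C, slow addition of 14; NH4Cl aq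
Reagents that add atoms: none
Why: Divalent samarium, made strongly reducing by HMPA, transfers an electron either to the C9 methyl ketone (ketyl) or to the cross-conjugated dienone (radical anion with spin at C5); both paths lead to the C9–C5 bond, and a second electron plus protonation at C4 by t-BuOH returns the C2=C15 enone. The closest known reaction type is the SmI2-mediated ketyl–olefin (ketone–enone) reductive cyclisation that gives cis-fused cyclopentanols. Ring B closes in the 5-exo-trig mode at C5, with C4 left outside the new ring. C5 is controlled by the preset C6 centre, because the three-atom tether reaches the ring olefin only on its own face (cis fusion); C9 is controlled by the transition state in which the bulky, electron-rich samarium-bound oxygen lies anti to the C4–C3 enolate arm, which places O11 trans to C4 and the C10 methyl cis to it. The step needs attack at C5 rather than C15 and survival of the product enone: closure at C15 would be a 6-exo attack on a neopentyl, methyl-bearing olefin terminus, and over-reduction is limited by using just over two equivalents of SmI2 at −78 °C with a weak proton donor.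

Step 11
Reactants: 15 (1S,3aS,8aS)-1-hydroxy-1,4,4,6-tetramethyl-2,3,3a,4,8,8a-hexahydroazulen-7(1H)-one
Product: 16 (1S,3aS,8aS)-1,4,4,6-tetramethyl-1-(triethylsilyloxy)-2,3,3a,4,8,8a-hexahydroazulen-7(1H)-one
Conditions: Et3SiOTf, 2,6-lutidine, CH2Cl2, −78 → 0 °C
Reagents that add atoms: triethylsilyl trifluoromethanesulfonate, CC[Si](CC)(CC)OS(=O)(=O)C(F)(F)F
Why: Silyl triflate silylation of the tertiary C9 hydroxyl removes the only acidic proton before the organometallic coupling; enol silylation of the enone needs a stronger base and higher temperature.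

Step 12
Reactants: 16 (1S,3aS,8aS)-1,4,4,6-tetramethyl-1-(triethylsilyloxy)-2,3,3a,4,8,8a-hexahydroazulen-7(1H)-one
Product: 17 (1S,3aS,7S,8aS)-1,4,4,6-tetramethyl-1-(triethylsilyloxy)-1,2,3,3a,4,7,8,8a-octahydroazulen-7-ol (C3 hydroxyl on the face of H5 and H6)
Conditions: (R)-2-methyl-CBS-oxazaborolidine (0.2 equiv), catecholborane, toluene, −78 °C
Reagents that add atoms: none
Why: Corey–Bakshi–Shibata reduction: the catalyst treats the methyl-substituted olefin arm as the large group and delivers hydride to one carbonyl face, so C3 is set as (S) by the reagent and not by the ring.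

Step 13
Reactants: 17 (1S,3aS,7S,8aS)-1,4,4,6-tetramethyl-1-(triethylsilyloxy)-1,2,3,3a,4,7,8,8a-octahydroazulen-7-ol
Product: 18 (1S,3aS,7S,8aS)-1,4,4,6-tetramethyl-1-(triethylsilyloxy)-1,2,3,3a,4,7,8,8a-octahydroazulen-7-yl pyridine-2-carboxylate
Conditions: picolinic acid, DCC, DMAP, CH2Cl2, 0 → 25 °C
Reagents that add atoms: picolinic acid, OC(=O)c1ccccn1
Why: Steglich esterification gives a stable allylic picolinate with retention at C3; its chelating leaving group is the one suited to copper-mediated γ-substitution.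

**Ring C/D half**

Step 14
Reactants: 19 2-methylcyclohexane-1,3-dione, 20 acrolein
Product: 21 3-(1-methyl-2,6-dioxocyclohexyl)propanal
Conditions: H2O, 25 °C
Reagents that add atoms: none
Why: Michael addition of the enolised dione to acrolein in water creates the quaternary C19 and brings in C21–C23.

Step 15
Reactants: 21 3-(1-methyl-2,6-dioxocyclohexyl)propanal
Product: 22 2-methyl-2-(4-methylpent-3-en-1-yl)cyclohexane-1,3-dione
Conditions: i-PrPPh3I, n-BuLi, THF, 0 °C; then 21, −78 → 0 °C
Reagents that add atoms: isopropyltriphenylphosphonium iodide, CC(C)[P+](c1ccccc1)(c1ccccc1)c1ccccc1.[I-]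
Why: Wittig olefination with a non-stabilised ylide should take the aldehyde in preference to the two hindered ketones flanking the quaternary carbon and installs C25–C27.

Step 16
Reactants: 22 2-methyl-2-(4-methylpent-3-en-1-yl)cyclohexane-1,3-dione
Product: 23 (2R,3R)-3-hydroxy-2-methyl-2-(4-methylpent-3-en-1-yl)cyclohexan-1-one
Conditions: (S)-2-methyl-CBS-oxazaborolidine (0.3 equiv), catecholborane, toluene–CH2Cl2, −78 → −40 °C
Reagents that add atoms: none
Why: Desymmetrising Corey–Bakshi–Shibata reduction: the catalyst fixes the carbinol as (R) with the quaternary carbon as large group, and of the two enantiotopic carbonyls the one whose open face lies beside the small methyl group reacts, so the hydroxyl ends cis to the side chain and C29 and C19 are set together.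

Step 17
Reactants: 23 (2R,3R)-3-hydroxy-2-methyl-2-(4-methylpent-3-en-1-yl)cyclohexan-1-one
Product: 24 (2R,3R)-2-{2-[(2S)-3,3-dimethyloxiran-2-yl]ethyl}-3-hydroxy-2-methylcyclohexan-1-one
Conditions: L-fructose-derived 1,2:4,5-di-O-isopropylidene ketone (0.3 equiv), Oxone, K2CO3, n-Bu4NHSO4, MeCN–CH2(OMe)2–aq. borate buffer (pH 10.5), 0 °C
Reagents that add atoms: potassium peroxymonosulfate (active part of Oxone), [K+].[O-]S(=O)(=O)OO
Why: Shi epoxidation: the chiral dioxirane transfers oxygen to the trisubstituted olefin through a spiro transition state, and the L-series ketone should set C23 as (S).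

Step 18
Reactants: 24 (2R,3R)-2-{2-[(2S)-3,3-dimethyloxiran-2-yl]ethyl}-3-hydroxy-2-methylcyclohexan-1-one
Product: 25 (3S,5aR,9aR)-3-hydroxy-2,2,5a-trimethyloctahydro-1-benzoxepin-6(2H)-one (cis-fused rings C/D, C18 ketone, C23 hydroxyl)
Conditions: BF3·OEt2 (0.2 equiv), CH2Cl2, −78 °C
Reagents that add atoms: none
Why: Lewis-acid-promoted intramolecular epoxide opening in the 7-endo mode: positive charge in the activated epoxide sits on the tertiary C25, so the C29 hydroxyl attacks there and forms O28–C25, while C23 keeps the epoxide oxygen and its configuration and the cis fusion follows from the cis hydroxyl/side-chain relation of 24.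

Step 19
Reactants: 25 (3S,5aR,9aR)-3-hydroxy-2,2,5a-trimethyloctahydro-1-benzoxepin-6(2H)-one
Product: 26 (3S,5aR,9aR)-3-(tert-butyldimethylsilyloxy)-2,2,5a-trimethyloctahydro-1-benzoxepin-6(2H)-one
Conditions: t-BuMe2SiOTf, 2,6-lutidine, CH2Cl2, 0 °C
Reagents that add atoms: tert-butyldimethylsilyl trifluoromethanesulfonate, CC(C)(C)[Si](C)(C)OS(=O)(=O)C(F)(F)F
Why: Silyl triflate silylation protects the hindered secondary C23 hydroxyl for the base, oxidation and hydride steps that follow.

Step 20
Reactants: 26 (3S,5aR,9aR)-3-(tert-butyldimethylsilyloxy)-2,2,5a-trimethyloctahydro-1-benzoxepin-6(2H)-one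
Product: 27 7-methyl derivative of 26 (C33 methyl on C32; both epimers at C32; C19, C23, C29 as in 26)
Conditions: LiN(i-Pr)2, THF, −78 °C; MeI, −78 → −20 °C
Reagents that add atoms: iodomethane, CI
Why: Enolate alkylation: the ketone can enolise only towards C32 because C19 is quaternary, so the methyl group enters at C32, whose configuration is erased in the next step.

Step 21
Reactants: 27 7-methyl derivative of 26
Product: 28 (3S,5aR,9aR)-3-(tert-butyldimethylsilyloxy)-2,2,5a,7-tetramethyl-2,3,4,5,5a,8,9,9a-octahydro-1-benzoxepin-6-yl trifluoromethanesulfonate (C18(OTf)=C32)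
Conditions: KN(SiMe3)2, THF, −78 → 0 °C; PhNTf2
Reagents that add atoms: N-phenylbis(trifluoromethanesulfonimide), O=S(=O)(N(c1ccccc1)S(=O)(=O)C(F)(F)F)C(F)(F)F
Why: O-Triflation of the only possible enolate gives the tetrasubstituted enol triflate regiospecifically.

Step 22
Reactants: 28 enol triflate
Product: 29 tert-butyl(dimethyl)silyl ether of 2,2,5a,7-tetramethyl-2,3,4,5,5a,8,9,9a-octahydro-1-benzoxepin-3-ol (C18H=C32(Me) olefin; C19, C23, C29 as in 26)
Conditions: Pd(OAc)2 (5 mol %), PPh3 (10 mol %), HCO2H, n-Bu3N, DMF, 60 °C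
Reagents that add atoms: none
Why: Palladium-catalysed formate reduction of an enol triflate (oxidative addition to zerovalent palladium, formate exchange, decarboxylation, reductive elimination) replaces the C18 oxygen by hydrogen and leaves the olefin at C18=C32.

Step 23
Reactants: 29 C18=C32 olefin
Product: 30 3-(tert-butyldimethylsilyloxy)-2,2,5a,7-tetramethyl-3,4,5,5a,9,9a-hexahydro-1-benzoxepin-8(2H)-one (C31 ketone conjugated with C32=C18; C19, C23, C29 as in 26)
Conditions: Rh2(cap)4 (cap = caprolactamate, 1 mol %), t-BuOOH (70 % aq., 5 equiv), K2CO3, CH2Cl2, 25 °C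
Reagents that add atoms: tert-butyl hydroperoxide, CC(C)(C)OO
Why: Dirhodium-catalysed allylic C–H oxidation with tert-butyl hydroperoxide: C31 is the only allylic methylene (C19 is quaternary), and the allyl radical is oxygenated at C31 rather than at the neopentyl C18.

Step 24
Reactants: 30 enone
Product: 31 (8R)-8-hydroxy compound from 30 (C31 carbinol, hydroxyl syn to the C20 methyl; allylic alcohol C31(OH)–C32(Me)=C18H)
Conditions: (S)-2-methyl-CBS-oxazaborolidine (0.2 equiv), catecholborane, toluene, −78 °C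
Reagents that add atoms: none
Why: Corey–Bakshi–Shibata reduction with the methyl-bearing olefin arm as large group sets C31 as (R) under reagent control; this carbinol later steers C18 and C32.

Step 25
Reactants: 31 allylic alcohol, 32 N,N-dimethylacetamide dimethyl acetal
Product: 33 2-[3-(tert-butyldimethylsilyloxy)-2,2,5a,7-tetramethyl-2,3,4,5,5a,6,9,9a-octahydro-1-benzoxepin-6-yl]-N,N-dimethylacetamide (C18 side chain syn to the C20 methyl; C31=C32 olefin)
Conditions: MeC(OMe)2NMe2 (5 equiv), xylene, 140 °C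
Reagents that add atoms: none
Why: Eschenmoser–Claisen rearrangement: the ketene N,O-acetal formed on the C31 oxygen undergoes a suprafacial [3,3] shift, so C17 bonds to C18 on the face that carried the C31–O bond, which sets C18 and moves the olefin to C31=C32.

Step 26
Reactants: 33 unsaturated amide
Product: 34 iodolactone (cis-fused γ-lactone O34–C16(=O)–C17–C18–C32; iodine on C31 trans to O34)
Conditions: I2 (3 equiv), THF–H2O (1:1), 25 °C, dark; Na2S2O3 aq
Reagents that add atoms: iodine, II; water, O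
Why: Iodolactonisation of a γ,δ-unsaturated amide: the amide oxygen opens the iodonium ion 5-exo at the tertiary C32 from the face of its own tether, so the lactone can only be cis-fused and C32 is set with O34 syn to C17; water then hydrolyses the iminium ion.

Step 27
Reactants: 34 iodolactone
Product: 35 cis-fused γ-lactone (34 without iodine; C31 is CH2)
Conditions: n-Bu3SnH, AIBN (cat.), benzene, 80 °C
Reagents that add atoms: none
Why: Radical-chain dehalogenation removes the secondary iodide without touching the lactone, the silyl ether or any stereocentre.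

Step 28
Reactants: 35 γ-lactone
Product: 36 diol (C16 primary alcohol and C32 tertiary alcohol; 24-O-TBS)
Conditions: LiAlH4, THF, 0 °C; NaOH aq work-up
Reagents that add atoms: none
Why: Hydride reduction of the lactone frees the C32 tertiary alcohol and the C16 primary alcohol.

Step 29
Reactants: 36 diol
Product: 37 primary iodide (C16–I, free C32 hydroxyl)
Conditions: I2, PPh3, imidazole, CH2Cl2, 0 °C
Reagents that add atoms: iodine, II
Why: Appel-type iodination acts on the primary alcohol only, since the tertiary alcohol cannot form a reactive alkoxyphosphonium ion at 0 °C.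

Step 30
Reactants: 37 primary iodide
Product: 38 C32 trimethylsilyl ether of 37
Conditions: Me3SiOTf, 2,6-lutidine, CH2Cl2, −78 °C
Reagents that add atoms: trimethylsilyl trifluoromethanesulfonate, C[Si](C)(C)OS(=O)(=O)C(F)(F)F
Why: Silylation of the tertiary hydroxyl removes the proton that would quench the organometallic and the nucleophile that could close a tetrahydrofuran onto C16.

**Union and end game**

Step 31
Reactants: 38 C32 trimethylsilyl ether iodide, 18 allylic picolinate
Product: 41 11-O-triethylsilyl-24-O-tert-butyldimethylsilyl-34-O-trimethylsilyl ether of the target, via alkyllithium 39 (not isolated), via alkylmagnesium bromide 40 (not isolated)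
Conditions: 38, t-BuLi (2.1 equiv), Et2O, −78 °C; MgBr2·OEt2, −78 → 0 °C; CuBr·SMe2 (0.5 equiv), THF, −78 °C; then 18, −78 → −20 °C
Reagents that add atoms: none
Why: Copper-mediated anti-SN2′ substitution of a secondary allylic picolinate by an alkylmagnesium reagent: the chelating picolinate activates the leaving group for γ-attack, the alkyl group bonds to C15 on the face opposite the C3–O bond (setting C15 with C16 anti to H5/H6) and the olefin moves to C2=C3.

Step 32
Reactants: 41 tris-silyl ether
Product: 42 target CNP0183476.6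
Conditions: HF·pyridine, pyridine, THF, 0 → 25 °C
Reagents that add atoms: none
Why: Fluoride-driven cleavage of the three Si–O bonds under buffered conditions should free O11, O24 and O34 without dehydrating the tertiary alcohols or moving the C2=C3 olefin.

**Compound list**

1 | hex-5-en-2-one | CC(=O)CCC=C | starting material
2 | 2-(but-3-en-1-yl)-2-methyl-1,3-dioxolane | CC1(CCC=C)OCCO1 | intermediate
3 | allyl methyl carbonate | C=CCOC(=O)OC | starting material
4 | methyl (2E)-5-(2-methyl-1,3-dioxolan-2-yl)pent-2-en-1-yl carbonate | COC(=O)OC/C=C/CCC1(C)OCCO1 | intermediate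
5 | 1-methoxy-2-methyl-1-(trimethylsilyloxy)prop-1-ene | COC(O[Si](C)(C)C)=C(C)C | starting material
6 | methyl (3S)-2,2-dimethyl-3-[2-(2-methyl-1,3-dioxolan-2-yl)ethyl]pent-4-enoate | CC1(CC[C@@H](C=C)C(C)(C)C(=O)OC)OCCO1 | intermediate
7 | (3S)-2,2-dimethyl-3-[2-(2-methyl-1,3-dioxolan-2-yl)ethyl]pent-4-enal | CC1(CC[C@@H](C=C)C(C)(C)C=O)OCCO1 | intermediate
8 | methyl 2-[bis(2,2,2-trifluoroethoxy)phosphoryl]propanoate | COC(=O)C(C)P(=O)(OCC(F)(F)F)OCC(F)(F)F | starting material
9 | methyl (2Z,5S)-2,4,4-trimethyl-5-[2-(2-methyl-1,3-dioxolan-2-yl)ethyl]hepta-2,6-dienoate | COC(=O)/C(C)=C\C(C)(C)[C@H](C=C)CCC1(C)OCCO1 | intermediate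
10 | (2Z,5S)-N-methoxy-N,2,4,4-tetramethyl-5-[2-(2-methyl-1,3-dioxolan-2-yl)ethyl]hepta-2,6-dienamide | CON(C)C(=O)/C(C)=C\C(C)(C)[C@H](C=C)CCC1(C)OCCO1 | intermediate
11 | vinylmagnesium bromide | C=C[Mg]Br | starting material
12 | (4Z,7S)-4,6,6-trimethyl-7-[2-(2-methyl-1,3-dioxolan-2-yl)ethyl]nona-1,4,8-trien-3-one | C=CC(=O)/C(C)=C\C(C)(C)[C@H](C=C)CCC1(C)OCCO1 | intermediate
13 | (5S)-2,4,4-trimethyl-5-[2-(2-methyl-1,3-dioxolan-2-yl)ethyl]cyclohepta-2,6-dien-1-one | CC1=CC(C)(C)[C@@H](CCC2(C)OCCO2)C=CC1=O | intermediate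
14 | (5S)-2,4,4-trimethyl-5-(3-oxobutyl)cyclohepta-2,6-dien-1-one | CC(=O)CC[C@H]1C=CC(=O)C(C)=CC1(C)C | intermediate
15 | (1S,3aS,8aS)-1-hydroxy-1,4,4,6-tetramethyl-2,3,3a,4,8,8a-hexahydroazulen-7(1H)-one | CC1=CC(C)(C)[C@H]2CC[C@](C)(O)[C@H]2CC1=O | intermediate
16 | (1S,3aS,8aS)-1,4,4,6-tetramethyl-1-(triethylsilyloxy)-2,3,3a,4,8,8a-hexahydroazulen-7(1H)-one | CC1=CC(C)(C)[C@H]2CC[C@](C)(O[Si](CC)(CC)CC)[C@H]2CC1=O | intermediate
17 | (1S,3aS,7S,8aS)-1,4,4,6-tetramethyl-1-(triethylsilyloxy)-1,2,3,3a,4,7,8,8a-octahydroazulen-7-ol | CC1=CC(C)(C)[C@H]2CC[C@](C)(O[Si](CC)(CC)CC)[C@H]2C[C@@H]1O | intermediate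
18 | (1S,3aS,7S,8aS)-1,4,4,6-tetramethyl-1-(triethylsilyloxy)-1,2,3,3a,4,7,8,8a-octahydroazulen-7-yl pyridine-2-carboxylate | CC1=CC(C)(C)[C@H]2CC[C@](C)(O[Si](CC)(CC)CC)[C@H]2C[C@@H]1OC(=O)c1ccccn1 | intermediate
19 | 2-methylcyclohexane-1,3-dione | CC1C(=O)CCCC1=O | starting material
20 | acrolein | C=CC=O | starting material
21 | 3-(1-methyl-2,6-dioxocyclohexyl)propanal | CC1(CCC=O)C(=O)CCCC1=O | intermediate
22 | 2-methyl-2-(4-methylpent-3-en-1-yl)cyclohexane-1,3-dione | CC(C)=CCCC1(C)C(=O)CCCC1=O | intermediate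
23 | (2R,3R)-3-hydroxy-2-methyl-2-(4-methylpent-3-en-1-yl)cyclohexan-1-one | CC(C)=CCC[C@@]1(C)C(=O)CCC[C@H]1O | intermediate
24 | (2R,3R)-2-{2-[(2S)-3,3-dimethyloxiran-2-yl]ethyl}-3-hydroxy-2-methylcyclohexan-1-one | CC1(C)O[C@H]1CC[C@@]1(C)C(=O)CCC[C@H]1O | intermediate
25 | (3S,5aR,9aR)-3-hydroxy-2,2,5a-trimethyloctahydro-1-benzoxepin-6(2H)-one | O=C1[C@]2(C)CC[C@H](O)C(C)(C)O[C@@H]2CCC1 | intermediate
26 | (3S,5aR,9aR)-3-(tert-butyldimethylsilyloxy)-2,2,5a-trimethyloctahydro-1-benzoxepin-6(2H)-one | O=C1[C@]2(C)CC[C@H](O[Si](C)(C)C(C)(C)C)C(C)(C)O[C@@H]2CCC1 | intermediate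
27 | 7-methyl derivative of 26 (C32 epimers) | O=C1[C@]2(C)CC[C@H](O[Si](C)(C)C(C)(C)C)C(C)(C)O[C@@H]2CCC1C | intermediate
28 | enol triflate of 27 (C18(OTf)=C32) | CC1=C(OS(=O)(=O)C(F)(F)F)[C@]2(C)CC[C@H](O[Si](C)(C)C(C)(C)C)C(C)(C)O[C@@H]2CC1 | intermediate
29 | C18=C32 olefin, 24-O-TBS | CC1=C[C@]2(C)CC[C@H](O[Si](C)(C)C(C)(C)C)C(C)(C)O[C@@H]2CC1 | intermediate
30 | C31 enone, 24-O-TBS | CC1=C[C@]2(C)CC[C@H](O[Si](C)(C)C(C)(C)C)C(C)(C)O[C@@H]2CC1=O | intermediate
31 | (R)-C31 allylic alcohol, hydroxyl syn to C20 methyl | CC1=C[C@]2(C)CC[C@H](O[Si](C)(C)C(C)(C)C)C(C)(C)O[C@@H]2C[C@H]1O | intermediate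
32 | N,N-dimethylacetamide dimethyl acetal | CC(OC)(OC)N(C)C | starting material
33 | C18 (dimethylcarbamoyl)methyl compound, C31=C32 olefin | CN(C)C(=O)C[C@H]1[C@]2(C)CC[C@H](O[Si](C)(C)C(C)(C)C)C(C)(C)O[C@@H]2CC=C1C | intermediate
34 | iodolactone | O=C1C[C@H]2[C@]3(C)CC[C@H](O[Si](C)(C)C(C)(C)C)C(C)(C)O[C@@H]3C[C@H](I)[C@@]2(C)O1 | intermediate
35 | cis-fused γ-lactone | O=C1C[C@H]2[C@]3(C)CC[C@H](O[Si](C)(C)C(C)(C)C)C(C)(C)O[C@@H]3CC[C@@]2(C)O1 | intermediate
36 | C16/C32 diol, 24-O-TBS | OCC[C@H]1[C@]2(C)CC[C@H](O[Si](C)(C)C(C)(C)C)C(C)(C)O[C@@H]2CC[C@@]1(C)O | intermediate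
37 | C16 iodide, free C32 hydroxyl | ICC[C@H]1[C@]2(C)CC[C@H](O[Si](C)(C)C(C)(C)C)C(C)(C)O[C@@H]2CC[C@@]1(C)O | intermediate
38 | C16 iodide, 34-O-TMS, 24-O-TBS | ICC[C@H]1[C@]2(C)CC[C@H](O[Si](C)(C)C(C)(C)C)C(C)(C)O[C@@H]2CC[C@@]1(C)O[Si](C)(C)C | intermediate
39 | C16 alkyllithium from 38 | [Li]CC[C@H]1[C@]2(C)CC[C@H](O[Si](C)(C)C(C)(C)C)C(C)(C)O[C@@H]2CC[C@@]1(C)O[Si](C)(C)C | intermediate
40 | C16 alkylmagnesium bromide from 39 | Br[Mg]CC[C@H]1[C@]2(C)CC[C@H](O[Si](C)(C)C(C)(C)C)C(C)(C)O[C@@H]2CC[C@@]1(C)O[Si](C)(C)C | intermediate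
41 | 11-O-TES, 24-O-TBS, 34-O-TMS ether of the target | CC1=CC[C@H]2[C@H](CC[C@]2(C)O[Si](CC)(CC)CC)C(C)(C)[C@@H]1CC[C@H]1[C@]2(C)CC[C@H](O[Si](C)(C)C(C)(C)C)C(C)(C)O[C@@H]2CC[C@@]1(C)O[Si](C)(C)C | intermediate
42 | CNP0183476.6 | CC1=CC[C@H]2[C@H](CC[C@]2(C)O)C(C)(C)[C@@H]1CC[C@H]1[C@]2(C)CC[C@H](O)C(C)(C)O[C@@H]2CC[C@@]1(C)O | target

**Count**

Total: 32 steps. Longest linear sequence: 19 steps (steps 14–32); the ring A/B half takes 13 steps before the union.

**Steps most likely to fail**

Step 10. Electron transfer to the cross-conjugated dienone may outrun C–C bond formation, so that material is lost to simple 1,4-reduction, dimerisation or over-reduction of the product enone. The fallback removes the reducible dienone before ring closure and sets out from 13. Luche reduction (NaBH4, CeCl3·7H2O, MeOH, −78 °C) should give the bis-allylic alcohol ketal F1. Neutral ketal cleavage (cat. I2, acetone, 25 °C) should give the keto dienol F2, in which only the methyl ketone can accept an electron. SmI2–HMPA–t-BuOH then closes ring B by 5-exo ketyl addition to the unactivated C4=C5 olefin through the same anti transition state and should give the diol F3. MnO2 (CH2Cl2) oxidises only the allylic C3 carbinol, and the route is rejoined at 15.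

Step 18. The hydroxyl may attack the secondary epoxide carbon C23 (6-exo closure to a tetrahydropyran), or the activated epoxide may rearrange by hydride shift. The fallback takes away the choice of site and sets out from 24. Et2Al(tmp) (diethylaluminium 2,2,6,6-tetramethylpiperidide, toluene, 0 °C) isomerises the epoxide to the allylic alcohol F4 without touching the C23–O bond. The less hindered allylic hydroxyl is silylated (t-BuMe2SiCl, imidazole, DMF, 0 °C) to the mono-silyl ether F5. Hg(OCOCF3)2 (MeCN, 0 °C) then brings about Markovnikov alkoxymercuration of the 1,1-disubstituted olefin by the C29 hydroxyl. This is a 7-exo closure at C25, and the only alternative would be an eight-membered ring. It should give the organomercurial F6, which n-Bu3SnH reduces to 26.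

Step 31. The organocopper species may substitute directly at C3 instead of at the hindered C15, the allylic ester may ionise with loss of configuration, or the halogen–metal exchange on the β-branched iodide may be incomplete. The fallback replaces substitution by carbonyl allylation and sets out from 35 and 17.
- Lactone 35 is reduced (i-Bu2AlH, CH2Cl2, −78 °C) to the lactol F7.
- Alcohol 17 is converted into the methyl carbonate F8 (ClCO2Me, pyridine) and borylated with inversion (Pd2(dba)3, B2pin2, DMSO, 50 °C) to the allylboronate F9.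
- F9 adds to the open hydroxy-aldehyde form of F7 (toluene, 60 °C) through a closed six-membered transition state. This forms C15–C16 on the boron-bearing face, moves the olefin to C2=C3 and should give the homoallylic diol F10.
- The C16 carbinol is removed by Barton–McCombie deoxygenation through the thiocarbonylimidazolide F11 (1,1′-thiocarbonyldiimidazole, DMAP; then n-Bu3SnH, AIBN, toluene, 90 °C) to the bis-silyl ether F12.
- HF·pyridine then rejoins the route at 42.

**Further compounds**

F1 | step 10 | (5S)-2,4,4-trimethyl-5-[2-(2-methyl-1,3-dioxolan-2-yl)ethyl]cyclohepta-2,6-dien-1-ol (carbinol epimers) | CC1=CC(C)(C)[C@@H](CCC2(C)OCCO2)C=CC1O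
F2 | step 10 | 4-[(1S)-4-hydroxy-5,7,7-trimethylcyclohepta-2,5-dien-1-yl]butan-2-one (carbinol epimers) | CC(=O)CC[C@H]1C=CC(O)C(C)=CC1(C)C
F3 | step 10 | (1S,3aS,8aS)-1,4,4,6-tetramethyl-1,2,3,3a,4,7,8,8a-octahydroazulene-1,7-diol (C7 epimers) | CC1=CC(C)(C)[C@H]2CC[C@](C)(O)[C@H]2CC1O
F4 | step 18 | (2R,3R)-3-hydroxy-2-[(3S)-3-hydroxy-4-methylpent-4-en-1-yl]-2-methylcyclohexan-1-one | C=C(C)[C@@H](O)CC[C@@]1(C)C(=O)CCC[C@H]1O
F5 | step 18 | (2R,3R)-2-[(3S)-3-(tert-butyldimethylsilyloxy)-4-methylpent-4-en-1-yl]-3-hydroxy-2-methylcyclohexan-1-one | C=C(C)[C@@H](O[Si](C)(C)C(C)(C)C)CC[C@@]1(C)C(=O)CCC[C@H]1O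
F6 | step 18 | 26 bearing a trifluoroacetoxymercurio group on one C25 methyl (C25 epimers) | O=C1[C@]2(C)CC[C@H](O[Si](C)(C)C(C)(C)C)C(C)(C[Hg]OC(=O)C(F)(F)F)O[C@@H]2CCC1
F7 | step 31 | lactol of 35 (C16 anomers) | OC1C[C@H]2[C@]3(C)CC[C@H](O[Si](C)(C)C(C)(C)C)C(C)(C)O[C@@H]3CC[C@@]2(C)O1
F8 | step 31 | methyl carbonate of 17 | CC1=CC(C)(C)[C@H]2CC[C@](C)(O[Si](CC)(CC)CC)[C@H]2C[C@@H]1OC(=O)OC
F9 | step 31 | C3 pinacol allylboronate (boron on the face opposite H5/H6), 11-O-TES | CC1=CC(C)(C)[C@H]2CC[C@](C)(O[Si](CC)(CC)CC)[C@H]2C[C@H]1B1OC(C)(C)C(C)(C)O1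
F10 | step 31 | C16-hydroxy compound (C16 epimers), 11-O-TES, 24-O-TBS, free O34–H | CC1=CC[C@H]2[C@H](CC[C@]2(C)O[Si](CC)(CC)CC)C(C)(C)[C@@H]1C(O)C[C@H]1[C@]2(C)CC[C@H](O[Si](C)(C)C(C)(C)C)C(C)(C)O[C@@H]2CC[C@@]1(C)O
F11 | step 31 | C16 O-(imidazol-1-ylthiocarbonyl) derivative of F10 | CC1=CC[C@H]2[C@H](CC[C@]2(C)O[Si](CC)(CC)CC)C(C)(C)[C@@H]1C(OC(=S)n1ccnc1)C[C@H]1[C@]2(C)CC[C@H](O[Si](C)(C)C(C)(C)C)C(C)(C)O[C@@H]2CC[C@@]1(C)O
F12 | step 31 | 11-O-triethylsilyl-24-O-tert-butyldimethylsilyl ether of 42 | CC1=CC[C@H]2[C@H](CC[C@]2(C)O[Si](CC)(CC)CC)C(C)(C)[C@@H]1CC[C@H]1[C@]2(C)CC[C@H](O[Si](C)(C)C(C)(C)C)C(C)(C)O[C@@H]2CC[C@@]1(C)O
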